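**Retrosynthetic overview**
1. Target ⇒ benzylic carbinol. The last step removes the carbinol oxygen through an ortho-quinone methide, so the benzylic carbon can come from an aldehyde.
2. Key disconnection C4–CH(OH)Ar: an umpolung carbonyl allylation. The terpene tertiary allylic alcohol (an allyl cation equivalent via its π-allylpalladium intermediate) is reversed by InI into an allylindium, which attacks one formyl carbon of jensenone through C4. Both carbons are electrophilic in their precursors, and the quaternary stereocentre is set here.
3. Terpene allylic diol ⇒ (−)-α-gurjunene: epoxidation and solvolytic cyclopropane opening install C5=C6 and the C11 hydroxyl.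
4. Jensenone ⇒ phloroglucinol: double formylation, then Friedel–Crafts isovalerylation.
5. Ring order: no ring is built. The five- and seven-membered rings (with C1, C7, C10) come from α-gurjunene, whose cyclopropane is opened before the fragments are joined; the benzene ring comes from phloroglucinol.

Assumption: terpene positions carry guaiane numbers (C1/C5 ring fusion, C4 quaternary carbon, C7 side-chain carbon, C10 methyl-bearing carbon, C11 carbinol carbon), and commercial (−)-α-gurjunene from gurjun balsam oil is taken as the (1R,6S,7R,10R) enantiomer, whose C1, C7 and C10 map onto the target.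

**Step 1**
Reactants: 1 phloroglucinol (benzene-1,3,5-triol)
Product: 3 2,4-diformylphloroglucinol (2,4,6-trihydroxybenzene-1,3-dicarbaldehyde), via bis-iminium dichloride 2 (not isolated)
Conditions: POCl3 (2.4 equiv), DMF (2.6 equiv), dioxane, 0 °C to rt; then H2O, 50 °C
Reagents that add atoms: N,N-dimethylformamide, CN(C)C=O; water, O
Why: Twofold Vilsmeier–Haack formylation of the very electron-rich triol and hydrolysis of bis-iminium salt 2 on aqueous work-up give the 2,4-dialdehyde, each formyl group deactivating the ring enough to stop before a third substitution; no stereocentre is involved.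

**Step 2**
Reactants: 3 2,4-diformylphloroglucinol; 4 isovaleryl chloride (3-methylbutanoyl chloride)
Product: 5 jensenone (2,4,6-trihydroxy-5-(3-methylbutanoyl)benzene-1,3-dicarbaldehyde)
Conditions: AlCl3 (4 equiv), PhNO2, 70 °C; then ice, aq HCl
Reagents that add atoms: none
Why: Friedel–Crafts acylation at the only unsubstituted ring carbon, which remains nucleophilic because it is ortho, ortho and para to the three hydroxyl groups; no stereocentre is involved.

**Step 3**
Reactants: 6 (−)-α-gurjunene
Product: 8 (1R,7R,10R)-guai-5-ene-4,11-diol, via α-gurjunene 4,5-epoxide 7 (not isolated)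
Conditions: dimethyldioxirane (1.1 equiv), acetone, −20 °C; then H2O, HClO4 (5 mol %), 0 °C
Reagents that add atoms: dimethyldioxirane, CC1(C)OO1; water, O
Why: Oxygen-atom transfer from the dioxirane epoxidises the tetrasubstituted alkene, and acid then opens the epoxide at C5 because that cation is cyclopropylcarbinyl, cleaves the C6–C11 bond (cyclopropylcarbinyl–homoallyl rearrangement, the manifold that turns 2-carene oxide into p-menth-2-ene-1,8-diol) and lets water capture the tertiary C11 cation, which installs C5=C6 and both hydroxyls while C1, C7 and C10 are untouched and the C4 carbinol configuration does not matter since C4 is ionised again in step 4.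

**Step 4**
Reactants: 8 (1R,7R,10R)-guai-5-ene-4,11-diol; 5 jensenone
Product: 10 2,4,6-trihydroxy-3-{hydroxy[(1R,4S,7R,10R)-11-hydroxyguai-5-en-4-yl]methyl}-5-(3-methylbutanoyl)benzaldehyde, via allylindium reagent 9 (not isolated)
Conditions: 5 (2.5 equiv), Pd(PPh3)4 (10 mol %), InI (2.2 equiv), THF–H2O (10:1), 40 °C; aq NH4Cl
Reagents that add atoms: none
Why: Umpolung carbonyl allylation (π-allylpalladium reversed by InI, Tamaru–Araki type): zerovalent palladium ionises the tertiary allylic alcohol to a π-allyl intermediate that is electrophilic at C4 and C6, monovalent indium reduces it to nucleophilic allylindium 9 with the metal on the less substituted C6, and 9 adds to one of the two equivalent formyl carbons of 5 through a closed six-membered transition state at the γ-carbon C4, so two carbons that are both electrophilic in 8 and 5 are joined and the quaternary centre is set with the new bond syn to H1, because the C6–In bond is pseudo-axial only on the face it shares with the pseudo-equatorial C7 hydroxyisopropyl group (O–In contact) and delivers the aldehyde anti to the C1–C10 bond, while the carbinol configuration is lost in step 5.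

**Step 5**
Reactants: 10 2,4,6-trihydroxy-3-{hydroxy[(1R,4S,7R,10R)-11-hydroxyguai-5-en-4-yl]methyl}-5-(3-methylbutanoyl)benzaldehyde
Product: 12 2,4,6-trihydroxy-3-{[(1R,4R,7R,10R)-11-hydroxyguai-5-en-4-yl]methyl}-5-(3-methylbutanoyl)benzaldehyde (the target), via ortho-quinone methide 11 (not isolated)
Conditions: Hantzsch ester (diethyl 2,6-dimethyl-1,4-dihydropyridine-3,5-dicarboxylate, 1.3 equiv), (PhO)2P(O)OH (10 mol %), CH2Cl2, rt
Reagents that add atoms: none
Why: Acid-catalysed loss of water from the doubly ortho-hydroxylated benzylic carbinol gives ortho-quinone methide 11, which cannot tautomerise because C4 is quaternary and is reduced at the methide carbon by hydride transfer from the Hantzsch ester (organocatalytic transfer hydrogenation) faster than the hydrogen-bonded formyl and ketone groups, the tertiary alcohol and the trisubstituted alkene surviving the weak acid; no stereocentre is created and C4 is not touched.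

**Compound list**
1 | phloroglucinol (benzene-1,3,5-triol) | Oc1cc(O)cc(O)c1 | starting material
2 | bis-iminium dichloride of 2,4-diformylphloroglucinol (not isolated) | C[N+](C)=Cc1c(O)cc(O)c(C=[N+](C)C)c1O.[Cl-].[Cl-] | intermediate
3 | 2,4-diformylphloroglucinol (2,4,6-trihydroxybenzene-1,3-dicarbaldehyde) | O=Cc1c(O)cc(O)c(C=O)c1O | intermediate
4 | isovaleryl chloride (3-methylbutanoyl chloride) | CC(C)CC(=O)Cl | starting material
5 | jensenone (2,4,6-trihydroxy-5-(3-methylbutanoyl)benzene-1,3-dicarbaldehyde) | CC(C)CC(=O)c1c(O)c(C=O)c(O)c(C=O)c1O | intermediate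
6 | (−)-α-gurjunene [(1R,6S,7R,10R)-aromadendr-4-ene; (1aR,4R,4aR,7bS)-1,1,4,7-tetramethyl-1a,2,3,4,4a,5,6,7b-octahydro-1H-cyclopropa[e]azulene] | CC1=C2[C@H]3[C@@H](CC[C@@H](C)[C@H]2CC1)C3(C)C | starting material
7 | α-gurjunene 4,5-epoxide (oxirane on the former C4=C5 bond; C1, C6, C7, C10 as in 6; epoxide face not assigned, both faces converge) (not isolated) | CC12OC13[C@H]4[C@@H](CC[C@@H](C)[C@H]3CC2)C4(C)C | intermediate
8 | (1R,7R,10R)-guai-5-ene-4,11-diol (tertiary allylic OH at C4, C5=C6, tertiary OH at C11; C4 epimers converge) | CC1(O)CC[C@H]2C1=C[C@H](C(C)(C)O)CC[C@H]2C | intermediate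
9 | allylindium reagent: guai-4-en-11-ol carrying In(I)(OH) on C6 (trivalent indium, σ-allyl form, C6 labile; C1, C7, C10 as in 8) (not isolated) | CC1=C2C([In](I)O)[C@@H](CC[C@@H](C)[C@H]2CC1)C(C)(C)O | intermediate
10 | 2,4,6-trihydroxy-3-{hydroxy[(1R,4S,7R,10R)-11-hydroxyguai-5-en-4-yl]methyl}-5-(3-methylbutanoyl)benzaldehyde (both carbinol epimers; benzylic carbon, H1 and the C7 side chain on one face, 4-CH3 and 10-CH3 on the other) | CC(C)CC(=O)c1c(O)c(C=O)c(O)c(C(O)[C@@]2(C)CC[C@H]3C2=C[C@H](C(C)(C)O)CC[C@H]3C)c1O | intermediate
11 | ortho-quinone methide from 10 (cyclohexadienone with exocyclic C=CH–C4 bond; terpene configuration as in 12) (not isolated) | CC(C)CC(=O)C1=C(O)C(=C[C@@]2(C)CC[C@H]3C2=C[C@H](C(C)(C)O)CC[C@H]3C)C(=O)C(C=O)=C1O | intermediate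
12 | 2,4,6-trihydroxy-3-{[(1R,4R,7R,10R)-11-hydroxyguai-5-en-4-yl]methyl}-5-(3-methylbutanoyl)benzaldehyde | CC(C)CC(=O)c1c(O)c(C=O)c(O)c(C[C@@]2(C)CC[C@H]3C2=C[C@H](C(C)(C)O)CC[C@H]3C)c1O | target

**Step count and risks**
Total steps: 5 (steps 1 and 3 each run two operations in one flask). Longest linear sequence: 4 steps (1 → 3 → 5 → 10 → 12); the terpene branch is 3 steps (6 → 8 → 10 → 12).

The three steps most likely to fail:

Step 4 (highest risk). Zerovalent palladium may fail to ionise the hindered tertiary allylic alcohol, or the acidic phenols of 5 may intercept the π-allyl intermediate. Attack through C6 instead of C4, or on the wrong face of C4, would also spoil the step. The fallback sets out from 6 and avoids both 8 and palladium. NBS in wet acetone at −20 °C triggers the same cyclopropane-opening relay with bromine at C4 and water at C11, giving 4-bromoguai-5-en-11-ol F1, used crude. InI in THF inserts directly into its allylic C–Br bond to give the allylindium bromide iodide F2, which adds to 5 through C4 as in step 4. The route is rejoined at 10.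

Step 3. The tetrasubstituted epoxide may undergo a semipinacol (Meinwald-type) shift to a ketone instead of the cyclopropane relay. The fallback sets out from 6 and uses no epoxide. PhSeCl in MeCN–H2O gives, by a seleniranium-triggered relay, 4-(phenylselanyl)guai-5-en-11-ol F3. H2O2 and pyridine at 0 °C oxidise it to the allylic selenoxide, whose [2,3]-sigmatropic shift and hydrolysis deliver the transposed allylic alcohol guai-4-ene-6,11-diol F4. F4 replaces 8 in step 4, is ionised to the same π-allyl intermediate, and the route is rejoined at 9.

Step 5. The methide carbon of 11 is hindered, so hydride transfer may be slow, and the free formyl group could be reduced or 11 could be captured by a phenol of a second molecule. The fallback sets out from 10. PhSH with catalytic (PhO)2P(O)OH traps 11 as the isolable benzylic phenyl sulfide F5 (thia-Michael addition). nBu3SnH and AIBN in toluene at 80 °C then cleave the benzylic C–S bond homolytically, and the route is rejoined at 12.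

**Further compounds**
F1 | step 4 | 4-bromoguai-5-en-11-ol (C1, C7, C10 as in 8; C4 not assigned) | CC1(Br)CC[C@H]2C1=C[C@H](C(C)(C)O)CC[C@H]2C
F2 | step 4 | allylindium bromide iodide: guai-4-en-11-ol carrying In(Br)(I) on C6 (trivalent indium, C6 labile) | CC1=C2C([In](Br)I)[C@@H](CC[C@@H](C)[C@H]2CC1)C(C)(C)O
F3 | step 3 | 4-(phenylselanyl)guai-5-en-11-ol (C1, C7, C10 as in 8; C4 not assigned) | CC1([Se]c2ccccc2)CC[C@H]3C1=C[C@H](C(C)(C)O)CC[C@H]3C
F4 | step 3 | (1R,7R,10R)-guai-4-ene-6,11-diol (C6 not assigned) | CC1=C2C(O)[C@@H](CC[C@@H](C)[C@H]2CC1)C(C)(C)O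
F5 | step 5 | 2,4,6-trihydroxy-3-{[(1R,4S,7R,10R)-11-hydroxyguai-5-en-4-yl](phenylsulfanyl)methyl}-5-(3-methylbutanoyl)benzaldehyde (both epimers at the sulfur-bearing carbon) | CC(C)CC(=O)c1c(O)c(C=O)c(O)c(C(Sc2ccccc2)[C@@]3(C)CC[C@H]4C3=C[C@H](C(C)(C)O)CC[C@H]4C)c1O
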